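## Retrosynthetic overview
1. The target is (2S)-6,8-diprenylpinocembrin. Rings A and B are bought (phloroacetophenone, benzaldehyde). Only ring C is built, and it is closed last.
2. The last disconnection is O1–C2: an enantioselective 6-endo oxa-Michael closure of 2',4',6'-trihydroxy-3',5'-diprenylchalcone. Its two ortho OH groups are equivalent, so only one constitutional isomer can form.
3. The chalcone Cα=Cβ bond comes from a protecting-group-free Claisen–Schmidt condensation of 3,5-diprenylphloroacetophenone with benzaldehyde.
4. The two aryl–prenyl bonds come from a double C-alkylation of phloroacetophenone with prenyl bromide.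

**Assumption:** the sense of induction in step 3 (quinidine-derived catalyst gives 2S) is predicted by analogy with intermolecular enone additions of this catalyst family. It must be confirmed on the product by chiral HPLC and CD (2S: positive band near 330 nm, negative band near 290 nm). The quinine-derived pseudo-enantiomer is equally available.

**Catalyst used in step 3 (commercial):** 3-{[3,5-bis(trifluoromethyl)phenyl]amino}-4-{[(9R)-6'-methoxycinchonan-9-yl]amino}cyclobut-3-ene-1,2-dione, called below "the quinidine-derived squaramide".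
SMILES: COC1=CC2=C(C=CN=C2C=C1)[C@H]([C@H]3C[C@@H]4CCN3C[C@@H]4C=C)NC5=C(NC6=CC(=CC(=C6)C(F)(F)F)C(F)(F)F)C(=O)C5=O

## Route

Step 1
Reactants: 1 2',4',6'-trihydroxyacetophenone (phloroacetophenone); 2 prenyl bromide (1-bromo-3-methylbut-2-ene)
Product: 4 1-[2,4,6-trihydroxy-3,5-bis(3-methylbut-2-en-1-yl)phenyl]ethan-1-one (3,5-diprenylphloroacetophenone), via monoprenyl ketone 3 (not isolated)
Conditions: 2 (2.1 equiv), KOH (2.1 equiv), H2O, 0 °C → rt, 4 h; chromatography
Reagents that add atoms: prenyl bromide, CC(C)=CCBr
Why: This is an SN2 C-alkylation of an acylphloroglucinol phenoxide, where water solvates the oxygen sites so the soft ring carbons C3 and then C5 attack the primary carbon of prenyl bromide; no stereocentre is formed.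

Step 2
Reactants: 4 3,5-diprenylphloroacetophenone; 5 benzaldehyde
Product: 7 (E)-3-phenyl-1-[2,4,6-trihydroxy-3,5-bis(3-methylbut-2-en-1-yl)phenyl]prop-2-en-1-one (2',4',6'-trihydroxy-3',5'-diprenylchalcone), via aldol adduct 6 (not isolated)
Conditions: LiN(SiMe3)2 (4.5 equiv), THF, −78 → 0 °C; 5 (1.1 equiv), −78 °C → rt, 12 h; inverse quench into 1 M HCl, 0 °C; fast chromatography or crystallisation to remove any racemic flavanone
Reagents that add atoms: benzaldehyde, O=Cc1ccccc1
Why: This is a Claisen–Schmidt aldol condensation through the lithium polyanion, in which the amide base deprotonates the three phenols and the methyl ketone, the enolate adds to non-enolisable benzaldehyde, E1cB loss of hydroxide gives the (E)-enone, and the phenoxides keep the chalcone open until the cold acid quench.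

Step 3
Reactants: 7 2',4',6'-trihydroxy-3',5'-diprenylchalcone
Product: 8 (2S)-5,7-dihydroxy-6,8-bis(3-methylbut-2-en-1-yl)-2-phenyl-2,3-dihydro-4H-chromen-4-one
Conditions: 3-{[3,5-bis(trifluoromethyl)phenyl]amino}-4-{[(9R)-6'-methoxycinchonan-9-yl]amino}cyclobut-3-ene-1,2-dione (10 mol %), toluene/CH2Cl2 4:1 (0.05 M), −20 °C, 48–72 h; AcOH (0.2 equiv) at −20 °C, short silica plug; recrystallise (hexane/EtOAc)
Reagents that add atoms: none
Why: Proposed new method: a catalytic enantioselective 6-endo-trig intramolecular oxa-Michael addition on a free, ester-less 2',6'-dihydroxychalcone, which has not been shown; one ortho OH (6') stays hydrogen-bonded to C=O and lowers the enone LUMO, taking over the role of the removable tert-butyl ester needed in the closest known reaction type (cinchona thiourea- or squaramide-catalysed oxa-Michael cyclisation of alkylidene β-keto esters to flavanones, and in nature the chalcone isomerase reaction); the squaramide NH pair binds the second lone pair of the same carbonyl oxygen and stabilises the enolate developing in the twisted s-trans conformer, while the quinuclidine nitrogen takes the proton of the free ortho OH (2') and passes it on to C3, so the phenoxide is guided to the Si face of Cβ and C2 is set as S; ring closure is strongly downhill for 2',6'-dihydroxychalcones because the 5-OH···O=C4 hydrogen bond is kept, the uncatalysed reaction is negligible in a non-polar solvent at −20 °C, and the acid quench stops retro-oxa-Michael racemisation.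

## Compound list
1 | 2',4',6'-trihydroxyacetophenone (phloroacetophenone) | CC(=O)c1c(O)cc(O)cc1O | starting material
2 | prenyl bromide (1-bromo-3-methylbut-2-ene) | CC(C)=CCBr | starting material
3 | 1-[2,4,6-trihydroxy-3-(3-methylbut-2-en-1-yl)phenyl]ethan-1-one (monoprenyl ketone, not isolated) | CC(=O)c1c(O)cc(O)c(CC=C(C)C)c1O | intermediate
4 | 1-[2,4,6-trihydroxy-3,5-bis(3-methylbut-2-en-1-yl)phenyl]ethan-1-one | CC(=O)c1c(O)c(CC=C(C)C)c(O)c(CC=C(C)C)c1O | intermediate
5 | benzaldehyde | O=Cc1ccccc1 | starting material
6 | 3-hydroxy-3-phenyl-1-[2,4,6-trihydroxy-3,5-bis(3-methylbut-2-en-1-yl)phenyl]propan-1-one (racemic aldol adduct, not isolated) | CC(C)=CCc1c(O)c(CC=C(C)C)c(O)c(C(=O)CC(O)c2ccccc2)c1O | intermediate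
7 | (E)-3-phenyl-1-[2,4,6-trihydroxy-3,5-bis(3-methylbut-2-en-1-yl)phenyl]prop-2-en-1-one | CC(C)=CCc1c(O)c(CC=C(C)C)c(O)c(C(=O)/C=C/c2ccccc2)c1O | intermediate
8 | (2S)-5,7-dihydroxy-6,8-bis(3-methylbut-2-en-1-yl)-2-phenyl-2,3-dihydro-4H-chromen-4-one | CC(C)=CCc1c(O)c(CC=C(C)C)c2c(c1O)C(=O)C[C@@H](c1ccccc1)O2 | target

## Step count and risks
Total steps: 3. Longest linear sequence: 3.

**Step 3 (proposed new step).**
- Risks:
  - The acidic 4'-OH may bind the catalyst in non-productive modes and lower the ee.
  - Traces of base may cause a racemic background reaction.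
  - Slow retro-oxa-Michael erosion of ee is possible.
- Fallback (known chemistry), from 7 back to 8:
  - Cyclise 7 without stereocontrol (NaOAc, EtOH, reflux) to the racemic flavanone F1.
  - Resolve it by preparative HPLC on an amylose tris(3,5-dimethylphenylcarbamate) phase (hexane/i-PrOH, 0.1 % HCO2H). This gives 8 and the (2R)-enantiomer F2.
  - Reopen F2 to 7 by brief treatment with concentrated aqueous KOH and an inverse quench into cold HCl, then recycle it.

**Step 2.**
- Risks: the tetra-anion may react slowly, the aldolate may revert, and part of the chalcone may close to racemic flavanone on work-up.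
- Fallback, from 4 back to 7:
  - Protect the two non-chelated phenols (MeOCH2Cl, i-Pr2NEt, CH2Cl2, 0 °C) to the bis-MOM ketone F3.
  - Run a classical Claisen–Schmidt condensation with 5 (KOH, EtOH, rt) to the bis-MOM chalcone F4.
  - Remove the acetals with dilute HCl in MeOH at rt to give 7, and separate any flavanone formed.

**Step 1.**
- Risks: mixtures containing the monoprenyl ketone 3, geminally dialkylated dearomatised products and O-prenyl ethers; about 35–45 % of 4 is expected.
- Fallback, from 1 back to 4: change from phenoxide alkylation to an acid-mediated Friedel–Crafts prenylation with 2-methylbut-3-en-2-ol (2.5 equiv) and BF3·OEt2 in dioxane at rt. This cannot give geminal or O-alkylation. It must be stopped early to avoid chroman formation. It makes no compound outside the list.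

## Further compounds
F1 | step 3 | rac-5,7-dihydroxy-6,8-bis(3-methylbut-2-en-1-yl)-2-phenyl-2,3-dihydro-4H-chromen-4-one | CC(C)=CCc1c(O)c(CC=C(C)C)c2c(c1O)C(=O)CC(c1ccccc1)O2
F2 | step 3 | (2R)-5,7-dihydroxy-6,8-bis(3-methylbut-2-en-1-yl)-2-phenyl-2,3-dihydro-4H-chromen-4-one | CC(C)=CCc1c(O)c(CC=C(C)C)c2c(c1O)C(=O)C[C@H](c1ccccc1)O2
F3 | step 2 | 1-[2-hydroxy-4,6-bis(methoxymethoxy)-3,5-bis(3-methylbut-2-en-1-yl)phenyl]ethan-1-one | CC(=O)c1c(O)c(CC=C(C)C)c(OCOC)c(CC=C(C)C)c1OCOC
F4 | step 2 | (E)-1-[2-hydroxy-4,6-bis(methoxymethoxy)-3,5-bis(3-methylbut-2-en-1-yl)phenyl]-3-phenylprop-2-en-1-one | COCOc1c(CC=C(C)C)c(O)c(C(=O)/C=C/c2ccccc2)c(OCOC)c1CC=C(C)C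
F0 | step 1 | none | none
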